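**Strategy.** Everything rests on cutting the bond between C1 of ring A and the carboxyl carbon, so that this carbon arrives last on an already assembled depside. In the precursor, ring A is a 2,6-dihydroxy-4-pentylphenyl ester. A symmetry plane through its C1 (aroyloxy) and C4 (pentyl) exchanges C3–H with C5–H, and each of these sites lies next to one phenolic OH and opposite the other. One TiCl4/Cl2CHOMe formylation therefore installs the missing carbon at a single, unambiguous position on the unprotected diol, sparing the less nucleophilic ring B and the aryl ester. Chlorite oxidation then gives the acid. The precursor comes from two benzenoid fragments by acylium esterification and hydrogenolysis.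

Key step: step 6

Remark: the target has no stereocentre; the only stereogenic carbon in the route is the CH(Cl)OMe carbon of transient 14, which forms racemic and is lost on work-up.
Remark: the carbonyl oxygen of aldehyde 15 is taken to come from water during hydrolysis of 14.
Remark: both ring A hydroxyls are deliberately left free in the precursor, because titanium–phenoxide binding is what directs the electrophile to ring A and away from ring B.

**Step 1**
Reactants: 1 2,4-dimethoxy-6-methylbenzoic acid; 2 iodoethane
Product: 4 2,4-dimethoxy-6-propylbenzoic acid, via benzylic dianion 3 (not isolated)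
Conditions: LiN(iPr)2 (2.2 equiv), THF, −78 to 0 °C; EtI (1.2 equiv), −78 °C to rt; aq. HCl
Reagents that add atoms: iodoethane (2), CCI
Why: Lateral lithiation of an o-toluic acid removes the carboxyl proton and then a proton of the ortho methyl group (the carbanion is stabilised as an extended carboxylate enediolate), and SN2 alkylation by iodoethane extends methyl to propyl, the amide base leaving the ring C–H bonds alone.

**Step 2**
Reactants: 5 olivetol (5-pentylbenzene-1,3-diol)
Product: 6 1,3-bis(benzyloxy)-5-pentylbenzene
Conditions: BnBr (2.3 equiv), K2CO3 (3 equiv), DMF, rt to 60 °C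
Reagents that add atoms: benzyl bromide, BrCc1ccccc1
Why: Williamson ether synthesis on both phenoxide oxygens, O-alkylation being favoured with K2CO3 in a dipolar aprotic solvent.

**Step 3**
Reactants: 6 1,3-bis(benzyloxy)-5-pentylbenzene
Product: 9 2,6-bis(benzyloxy)-4-pentylphenol, via aryllithium 7 (not isolated), via dimethyl arylboronate 8 (not isolated)
Conditions: n-BuLi (1.15 equiv), THF, 0 °C to rt; B(OMe)3, −78 °C to rt; AcOH, 30% H2O2, 0 °C to rt; aq. Na2SO3
Reagents that add atoms: hydrogen peroxide, OO
Why: Directed ortho-metalation lithiates the ring C–H flanked by both benzyloxy oxygens, the aryllithium is trapped as the boronate, and boronate oxidation (peroxide-induced aryl shift from boron to oxygen) under acetic acid buffering should give the phenol before protodeboronation can compete.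

**Step 4**
Reactants: 4 2,4-dimethoxy-6-propylbenzoic acid; 9 2,6-bis(benzyloxy)-4-pentylphenol
Product: 11 2,6-bis(benzyloxy)-4-pentylphenyl 2,4-dimethoxy-6-propylbenzoate, via mixed trifluoroacetic anhydride 10 (not isolated)
Conditions: (CF3CO)2O (3 equiv), toluene, 0 °C to rt; cold aq. NaHCO3
Reagents that add atoms: none
Why: Depside-type esterification through the mixed trifluoroacetic anhydride, which ionises to the linear, methoxy-stabilised acylium ion of the di-ortho-substituted acid and so should acylate even the flanked phenol oxygen, where a tetrahedral-intermediate pathway would be blocked.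

**Step 5**
Reactants: 11 2,6-bis(benzyloxy)-4-pentylphenyl 2,4-dimethoxy-6-propylbenzoate
Product: 12 2,6-dihydroxy-4-pentylphenyl 2,4-dimethoxy-6-propylbenzoate
Conditions: H2 (1 atm), 10% Pd/C, EtOAc, rt
Reagents that add atoms: none
Why: Catalytic hydrogenolysis of the two benzyl aryl ethers is neutral, so the aryl ester, the methyl ethers and both rings should survive and no base is present to drive acyl transfer to a neighbouring hydroxyl.

**Step 6**
Reactants: 12 2,6-dihydroxy-4-pentylphenyl 2,4-dimethoxy-6-propylbenzoate; 13 dichloromethyl methyl ether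
Product: 15 3-formyl-2,6-dihydroxy-4-pentylphenyl 2,4-dimethoxy-6-propylbenzoate, via chloro(methoxy)methyl arene 14 (not isolated)
Conditions: TiCl4 (3 equiv), CH2Cl2, 0 °C, 30 min; Cl2CHOMe (1.1 equiv), 0 °C; ice-cold 1 M HCl
Reagents that add atoms: dichloromethyl methyl ether (13), COC(Cl)Cl; water, O
Why: TiCl4 binds the phenolic oxygens of ring A and ionises Cl2CHOMe to the chloro(methoxy)methyl cation, which attacks the ring A carbon adjacent to one titanium-bound oxygen and opposite the other; rearomatisation with loss of HCl gives α-chloro ether 14, and aqueous work-up hydrolyses it to aldehyde 15. This is a Rieche formylation, an established method for ortho-formylation of resorcinol-type phenols. The step forms one C–C bond, closes no ring and leaves no stereocentre. Regiochemistry on ring A needs no control, because the mirror plane through C1 and C4 of the phenyl ester makes C3 and C5 the same site. Ring selectivity should be secured by the two free hydroxyls, which make ring A far more nucleophilic and deliver the electrophile through titanium coordination, whereas ring B carries only methyl ethers and a TiCl4-complexed ester carbonyl; a second formylation is held back by the new titanium-chelated aldehyde and by the 1.1 equivalents of 13. The acidic, non-nucleophilic medium at 0 °C should leave the hindered aryl ester in place and generates no free phenoxide that could start acyl transfer.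

**Step 7**
Reactants: 15 3-formyl-2,6-dihydroxy-4-pentylphenyl 2,4-dimethoxy-6-propylbenzoate
Product: 16 merochlorophaeic acid (3-[(2,4-dimethoxy-6-propylbenzoyl)oxy]-2,4-dihydroxy-6-pentylbenzoic acid)
Conditions: NaClO2 (3 equiv), NaH2PO4 (4 equiv), 2-methylbut-2-ene (20 equiv), t-BuOH/THF/H2O, 0 °C to rt; acidify cold, no heating
Reagents that add atoms: sodium chlorite NaClO2, [Na+].[O-]Cl=O
Why: Pinnick (Lindgren) oxidation converts the aldehyde to the acid through its chlorous acid adduct, the alkene scavenges HOCl before it can chlorinate the activated free C–H of ring A, and the buffered, mildly acidic medium should spare the ester and the decarboxylation-prone salicylic acid.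

**Compound list**
1 | 2,4-dimethoxy-6-methylbenzoic acid | Cc1cc(OC)cc(OC)c1C(=O)O | starting material
2 | iodoethane | CCI | starting material
3 | lithium 2-(lithiomethyl)-4,6-dimethoxybenzoate (not isolated) | [Li]Cc1cc(OC)cc(OC)c1C(=O)O[Li] | intermediate
4 | 2,4-dimethoxy-6-propylbenzoic acid | CCCc1cc(OC)cc(OC)c1C(=O)O | intermediate
5 | olivetol (5-pentylbenzene-1,3-diol) | CCCCCc1cc(O)cc(O)c1 | starting material
6 | 1,3-bis(benzyloxy)-5-pentylbenzene | CCCCCc1cc(OCc2ccccc2)cc(OCc2ccccc2)c1 | intermediate
7 | [2,6-bis(benzyloxy)-4-pentylphenyl]lithium (not isolated) | [Li]c1c(OCc2ccccc2)cc(CCCCC)cc1OCc1ccccc1 | intermediate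
8 | dimethyl [2,6-bis(benzyloxy)-4-pentylphenyl]boronate (not isolated) | COB(OC)c1c(OCc2ccccc2)cc(CCCCC)cc1OCc1ccccc1 | intermediate
9 | 2,6-bis(benzyloxy)-4-pentylphenol | CCCCCc1cc(OCc2ccccc2)c(O)c(OCc2ccccc2)c1 | intermediate
10 | 2,4-dimethoxy-6-propylbenzoic trifluoroacetic anhydride (not isolated) | CCCc1cc(OC)cc(OC)c1C(=O)OC(=O)C(F)(F)F | intermediate
11 | 2,6-bis(benzyloxy)-4-pentylphenyl 2,4-dimethoxy-6-propylbenzoate | CCCCCc1cc(OCc2ccccc2)c(OC(=O)c2c(CCC)cc(OC)cc2OC)c(OCc2ccccc2)c1 | intermediate
12 | 2,6-dihydroxy-4-pentylphenyl 2,4-dimethoxy-6-propylbenzoate | CCCCCc1cc(O)c(OC(=O)c2c(CCC)cc(OC)cc2OC)c(O)c1 | intermediate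
13 | dichloromethyl methyl ether | COC(Cl)Cl | starting material
14 | 3-[chloro(methoxy)methyl]-2,6-dihydroxy-4-pentylphenyl 2,4-dimethoxy-6-propylbenzoate (racemic, not isolated) | CCCCCc1cc(O)c(OC(=O)c2c(CCC)cc(OC)cc2OC)c(O)c1C(Cl)OC | intermediate
15 | 3-formyl-2,6-dihydroxy-4-pentylphenyl 2,4-dimethoxy-6-propylbenzoate | CCCCCc1cc(O)c(OC(=O)c2c(CCC)cc(OC)cc2OC)c(O)c1C=O | intermediate
16 | merochlorophaeic acid | CCCCCc1cc(O)c(OC(=O)c2c(CCC)cc(OC)cc2OC)c(O)c1C(=O)O | target

**Step count.** Total: 7 steps. Longest linear sequence: 6 steps (5 → 6 → 9 → 11 → 12 → 15 → 16); the ring B branch (1 → 4) is one step and joins at step 4.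

**Steps most likely to fail**

1. Step 6. The electrophile may attack the dimethoxy-substituted ring B, ring A may be formylated twice, or the Lewis acid may promote acyl transfer or ester cleavage. The fallback puts the ring A carbon in place before ring B is attached; it sets out from phenol 9 and comes back to the route at target 16. Vilsmeier–Haack formylation of 9 (POCl3, DMF, 0 °C to rt; aq. NaOAc) should occur at the ring carbon ortho to one benzyloxy group and para to the other. It passes through N-{[2,4-bis(benzyloxy)-3-hydroxy-6-pentylphenyl]methylidene}-N-methylmethanaminium chloride F1 and gives 2,4-bis(benzyloxy)-3-hydroxy-6-pentylbenzaldehyde F2. Chlorite oxidation (NaClO2, NaH2PO4, 2-methylbut-2-ene) gives 2,4-bis(benzyloxy)-3-hydroxy-6-pentylbenzoic acid F3. Selective carboxylate alkylation (BnBr, KHCO3, DMF) gives benzyl 2,4-bis(benzyloxy)-3-hydroxy-6-pentylbenzoate F4. Coupling of F4 with acid 4 through mixed anhydride 10 ((CF3CO)2O, toluene) gives benzyl 2,4-bis(benzyloxy)-3-[(2,4-dimethoxy-6-propylbenzoyl)oxy]-6-pentylbenzoate F5. Hydrogenolysis (H2, Pd/C, EtOAc) removes all three benzyl groups to give 16.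

2. Step 4. The acylium ion may acylate a ring carbon of the very electron-rich phenol, or trifluoroacetylation of the flanked hydroxyl may outrun aroylation. The fallback forms the ester by making the bond from the ring A carbon to oxygen instead of the acyl–oxygen bond; it sets out from acid 4 and comes back at precursor 12, so steps 2, 3 and 5 are also bypassed. Commercial 5-pentylcyclohexane-1,3-dione undergoes diazo transfer (4-acetamidobenzenesulfonyl azide, Et3N, MeCN) to 2-diazo-5-pentylcyclohexane-1,3-dione F6. Rh2(OAc)4 (1 mol%) in CH2Cl2 at 40 °C with acid 4 should give O–H insertion of the carbenoid into the carboxylic acid, affording racemic 2-hydroxy-6-oxo-4-pentylcyclohex-1-en-1-yl 2,4-dimethoxy-6-propylbenzoate F7. Dehydrogenation (DDQ, dioxane, reflux) aromatises F7 to 12.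

3. Step 3. Butyllithium may deprotonate a benzylic CH2 of a benzyl ether, leading to Wittig rearrangement, or the di-ortho-alkoxy boronate may protodeboronate before it is oxidised. The fallback uses protecting groups without benzylic hydrogens and a different coupling and unmasking; it sets out from olivetol 5 and comes back at precursor 12. MOMCl and iPr2NEt in CH2Cl2 give 1,3-bis(methoxymethoxy)-5-pentylbenzene F8. n-BuLi in THF at 0 °C gives [2,6-bis(methoxymethoxy)-4-pentylphenyl]lithium F9, B(OMe)3 gives dimethyl [2,6-bis(methoxymethoxy)-4-pentylphenyl]boronate F10, and AcOH/H2O2 gives 2,6-bis(methoxymethoxy)-4-pentylphenol F11. Acid 4 is converted with (COCl)2 and catalytic DMF into 2,4-dimethoxy-6-propylbenzoyl chloride F12, which acylates the sodium phenoxide of F11 (NaH, THF) to give 2,6-bis(methoxymethoxy)-4-pentylphenyl 2,4-dimethoxy-6-propylbenzoate F13. HCl in MeOH at 40 °C removes both acetals to give 12.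

**Further compounds**
F1 | step 6 | N-{[2,4-bis(benzyloxy)-3-hydroxy-6-pentylphenyl]methylidene}-N-methylmethanaminium chloride | CCCCCc1cc(OCc2ccccc2)c(O)c(OCc2ccccc2)c1C=[N+](C)C.[Cl-]
F2 | step 6 | 2,4-bis(benzyloxy)-3-hydroxy-6-pentylbenzaldehyde | CCCCCc1cc(OCc2ccccc2)c(O)c(OCc2ccccc2)c1C=O
F3 | step 6 | 2,4-bis(benzyloxy)-3-hydroxy-6-pentylbenzoic acid | CCCCCc1cc(OCc2ccccc2)c(O)c(OCc2ccccc2)c1C(=O)O
F4 | step 6 | benzyl 2,4-bis(benzyloxy)-3-hydroxy-6-pentylbenzoate | CCCCCc1cc(OCc2ccccc2)c(O)c(OCc2ccccc2)c1C(=O)OCc1ccccc1
F5 | step 6 | benzyl 2,4-bis(benzyloxy)-3-[(2,4-dimethoxy-6-propylbenzoyl)oxy]-6-pentylbenzoate | CCCCCc1cc(OCc2ccccc2)c(OC(=O)c2c(CCC)cc(OC)cc2OC)c(OCc2ccccc2)c1C(=O)OCc1ccccc1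
F6 | step 4 | 2-diazo-5-pentylcyclohexane-1,3-dione | CCCCCC1CC(=O)C(=[N+]=[N-])C(=O)C1
F7 | step 4 | 2-hydroxy-6-oxo-4-pentylcyclohex-1-en-1-yl 2,4-dimethoxy-6-propylbenzoate (racemic) | CCCCCC1CC(O)=C(OC(=O)c2c(CCC)cc(OC)cc2OC)C(=O)C1
F8 | step 3 | 1,3-bis(methoxymethoxy)-5-pentylbenzene | CCCCCc1cc(OCOC)cc(OCOC)c1
F9 | step 3 | [2,6-bis(methoxymethoxy)-4-pentylphenyl]lithium | [Li]c1c(OCOC)cc(CCCCC)cc1OCOC
F10 | step 3 | dimethyl [2,6-bis(methoxymethoxy)-4-pentylphenyl]boronate | COB(OC)c1c(OCOC)cc(CCCCC)cc1OCOC
F11 | step 3 | 2,6-bis(methoxymethoxy)-4-pentylphenol | CCCCCc1cc(OCOC)c(O)c(OCOC)c1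
F12 | step 3 | 2,4-dimethoxy-6-propylbenzoyl chloride | CCCc1cc(OC)cc(OC)c1C(Cl)=O
F13 | step 3 | 2,6-bis(methoxymethoxy)-4-pentylphenyl 2,4-dimethoxy-6-propylbenzoate | CCCCCc1cc(OCOC)c(OC(=O)c2c(CCC)cc(OC)cc2OC)c(OCOC)c1
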